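Ring D is cut at C3''–C2'' and O–C2'' together. It is a 2‑substituted dihydrobenzofuran whose methylene C3'' sits on C2' and whose ether oxygen sits on C3' of ring C, so this CH2–aryl–O unit is a latent ortho‑quinone methide and C2'' is a one‑carbon ylide carbon. A [4+1] annulation of that methide with a cinchona‑derived ammonium ylide of tert‑butyl bromoacetate closes ring D and sets the (S) centre at C2'' in one operation, leaving an ester that becomes the dimethylcarbinol. The precursor is the complete geranylated 2‑arylbenzofuran bearing a free C3' phenol, a C2' tosylmethyl group and triisopropylsilyl ethers on O5' and O6.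

Key step: step 13

Abbreviations and locants: geranyl = (2E)‑3,7‑dimethylocta‑2,6‑dien‑1‑yl; TIPS = triisopropylsilyl; benzofuran rings A and B carry plain locants, ring C primed locants, ring D double‑primed locants.

Of the O‑methylquinidine and O‑methylquinine salts, the pseudoenantiomer that gives the (2S) ester is used in step 13; a trial on plain 2‑(tosylmethyl)phenol shows the sense of induction.

Design remark: TIPS ethers are used on O6 and O5' because both must survive aqueous phosphate (step 8) and Cs2CO3 (step 13); a free O5' phenoxide, para to the sulfonylmethyl carbon, would open a para‑quinone methide pathway.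

Step 1
Reactants: 1 2,4‑dihydroxybenzaldehyde; 2 geranyl bromide
Product: 3 3‑geranyl‑2,4‑dihydroxybenzaldehyde
Conditions: KOH (10% aq), rt
Reagents that add atoms: none
Why: Phenoxide C‑allylation: in aqueous KOH the resorcinol dianion is alkylated on carbon, and C3 between the two oxygens is the doubly activated site, so the geranyl group should enter there by direct SN2 displacement with its E olefin intact, while O‑alkylated and C5 isomers are removed by chromatography.

Step 2
Reactants: 3 3‑geranyl‑2,4‑dihydroxybenzaldehyde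
Product: 4 3‑geranyl‑2‑hydroxy‑4‑(triisopropylsilyloxy)benzaldehyde
Conditions: TIPSCl (1.1 equiv), imidazole, DMF, 0 °C → rt
Reagents that add atoms: triisopropylsilyl chloride CC(C)[Si](Cl)(C(C)C)C(C)C
Why: Silyl ether formation: the C2 hydroxyl is hydrogen‑bonded to the aldehyde and flanked on both sides, so the bulky silyl chloride should react only at the more acidic C4 hydroxyl.

Step 3
Reactants: 4 3‑geranyl‑2‑hydroxy‑4‑(triisopropylsilyloxy)benzaldehyde
Product: 5 6‑(2,2‑dibromoethenyl)‑2‑geranyl‑3‑(triisopropylsilyloxy)phenol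
Conditions: CBr4 (1.5 equiv), PPh3 (3 equiv), Et3N, CH2Cl2, 0 °C
Reagents that add atoms: tetrabromomethane BrC(Br)(Br)Br
Why: Ramirez dibromoolefination (first stage of a Corey–Fuchs sequence): Ph3P=CBr2 formed from CBr4 and PPh3 condenses with the aldehyde in a Wittig reaction, the free phenol being tolerated as its triethylammonium salt and the silyl ether and isolated olefins being inert.

Step 4
Reactants: 5 6‑(2,2‑dibromoethenyl)‑2‑geranyl‑3‑(triisopropylsilyloxy)phenol
Product: 6 2‑bromo‑7‑geranyl‑6‑(triisopropylsilyloxy)‑1‑benzofuran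
Conditions: CuI (5 mol %), K3PO4 (2 equiv), THF, 80 °C
Reagents that add atoms: none
Why: Intramolecular Ullmann‑type C–O coupling: the copper phenoxide engages the vinylic C–Br bond cis to the ring and closes the furan, leaving the geminal bromide as the C2 bromide of the benzofuran.

Step 5
Reactants: 7 1‑bromo‑3,5‑dimethoxybenzene
Product: 8 2‑bromo‑4,6‑dimethoxybenzaldehyde
Conditions: POCl3, DMF, 0 → 90 °C; then ice‑water
Reagents that add atoms: N,N‑dimethylformamide CN(C)C=O; water O
Why: Vilsmeier–Haack formylation: the position ortho to bromine is para to one methoxy group and ortho to the other and should be the main site of attack, the symmetrical 4‑bromo‑2,6‑dimethoxy isomer being removed by crystallisation.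

Step 6
Reactants: 8 2‑bromo‑4,6‑dimethoxybenzaldehyde
Product: 9 2‑bromo‑4,6‑dihydroxybenzaldehyde
Conditions: BBr3 (4 equiv), CH2Cl2, −78 °C → rt; then H2O
Reagents that add atoms: none
Why: Lewis acid cleavage of aryl methyl ethers with BBr3 should free both phenols, the one ortho to the formyl group first through chelation, while the aryl bromide and the aldehyde are untouched.

Step 7
Reactants: 9 2‑bromo‑4,6‑dihydroxybenzaldehyde
Product: 10 2‑bromo‑6‑hydroxy‑4‑(triisopropylsilyloxy)benzaldehyde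
Conditions: TIPSCl (1.05 equiv), imidazole, CH2Cl2, 0 °C
Reagents that add atoms: triisopropylsilyl chloride CC(C)[Si](Cl)(C(C)C)C(C)C
Why: Selective silyl ether formation as in step 2: the C6 hydroxyl is hydrogen‑bonded to the formyl group, so the silyl chloride should take the C4 hydroxyl para to it.

Step 8
Reactants: 6 2‑bromo‑7‑geranyl‑6‑(triisopropylsilyloxy)‑1‑benzofuran; 10 2‑bromo‑6‑hydroxy‑4‑(triisopropylsilyloxy)benzaldehyde
Product: 13 2‑[7‑geranyl‑6‑(triisopropylsilyloxy)‑1‑benzofuran‑2‑yl]‑6‑hydroxy‑4‑(triisopropylsilyloxy)benzaldehyde, via 2‑lithiobenzofuran 11 (not isolated), via lithium triisopropyl borate 12 (not isolated)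
Conditions: 6 (1.3 equiv), n‑BuLi, THF, −78 °C; B(OiPr)3, −78 °C → rt; then 10, Pd(OAc)2 (3 mol %), XPhos (6 mol %), aq K3PO4, 40 °C
Reagents that add atoms: none
Why: Bromine–lithium exchange and borylation give a lithium triisopropyl borate that enters a Suzuki–Miyaura coupling under mild aqueous phosphate with the aryl bromide, which is activated by its ortho formyl group, and using the ate complex in situ keeps protodeboronation of the furan‑2‑yl boron species low.

Step 9
Reactants: 13 2‑[7‑geranyl‑6‑(triisopropylsilyloxy)‑1‑benzofuran‑2‑yl]‑6‑hydroxy‑4‑(triisopropylsilyloxy)benzaldehyde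
Product: 14 3‑[7‑geranyl‑6‑(triisopropylsilyloxy)‑1‑benzofuran‑2‑yl]‑2‑(hydroxymethyl)‑5‑(triisopropylsilyloxy)phenol
Conditions: NaBH4, THF–MeOH, 0 °C; aq NH4Cl; used crude
Reagents that add atoms: none
Why: Borohydride reduction of the aldehyde to the benzylic alcohol, with silyl ethers, olefins and the benzofuran inert to the hydride.

Step 10
Reactants: 14 3‑[7‑geranyl‑6‑(triisopropylsilyloxy)‑1‑benzofuran‑2‑yl]‑2‑(hydroxymethyl)‑5‑(triisopropylsilyloxy)phenol
Product: 15 3‑[7‑geranyl‑6‑(triisopropylsilyloxy)‑1‑benzofuran‑2‑yl]‑2‑[(4‑methylphenyl)sulfonylmethyl]‑5‑(triisopropylsilyloxy)phenol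
Conditions: p‑TolSO2H (2 equiv, freshly liberated from its sodium salt), CH2Cl2, 0 °C → rt
Reagents that add atoms: p‑toluenesulfinic acid Cc1ccc(cc1)S(=O)O
Why: Acid‑promoted benzylic substitution (S‑alkylation of a sulfinate): the ortho hydroxyl and para silyloxy groups let the benzylic alcohol ionise at the acidity of the sulfinic acid itself, and the soft sulfur of the excess sulfinate should capture the cation as the sulfone before the geranyl chain or a second arene can react.

Step 11
Reactants: 16 quinidine or quinine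
Product: 17 O‑methylquinidine or O‑methylquinine
Conditions: NaH, DMF, 0 °C; MeI (1.05 equiv), 0 °C → rt
Reagents that add atoms: iodomethane CI
Why: Williamson etherification: the C9 sodium alkoxide is far more nucleophilic than the quinuclidine nitrogen, so one equivalent of MeI should give the methyl ether, which blocks later lactonisation of the ammonium ester onto this oxygen.

Step 12
Reactants: 17 O‑methylquinidine or O‑methylquinine; 18 tert‑butyl bromoacetate
Product: 19 1‑(2‑tert‑butoxy‑2‑oxoethyl)‑O‑methylquinidinium or ‑quininium bromide (quaternised at the quinuclidine nitrogen)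
Conditions: 17 (1.05 equiv), THF, rt; precipitation with Et2O
Reagents that add atoms: none
Why: Menshutkin quaternisation: the quinuclidine nitrogen, much more nucleophilic than the quinoline nitrogen, displaces bromide from the α‑bromo ester, and isolating the salt removes free bromoacetate that would otherwise O‑alkylate the phenoxide in step 13.

Step 13
Reactants: 15 3‑[7‑geranyl‑6‑(triisopropylsilyloxy)‑1‑benzofuran‑2‑yl]‑2‑[(4‑methylphenyl)sulfonylmethyl]‑5‑(triisopropylsilyloxy)phenol; 19 1‑(2‑tert‑butoxy‑2‑oxoethyl)‑O‑methylquinidinium or ‑quininium bromide, as required for the (2S) ester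
Product: 23 tert‑butyl (2S)‑4‑[7‑geranyl‑6‑(triisopropylsilyloxy)‑1‑benzofuran‑2‑yl]‑6‑(triisopropylsilyloxy)‑2,3‑dihydro‑1‑benzofuran‑2‑carboxylate, via ortho‑quinone methide 20 (not isolated), via ammonium ylide 21 (not isolated), via betaine 22 (not isolated)
Conditions: 19 (2 equiv), Cs2CO3 (4 equiv), CH2Cl2, 0 °C → rt, 15 added slowly
Reagents that add atoms: none
Why: Cs2CO3 deprotonates the C3' phenol, toluenesulfinate leaves in an E1cB elimination to give the ring C ortho‑quinone methide, and the same base turns the ammonium salt into its ester‑stabilised ylide. The ylide carbon adds to the exocyclic methylene (C3''–C2''), ring C rearomatises, and the C3' phenoxide displaces the alkaloid from C2'' with inversion (O–C2''), closing ring D in the 5‑exo‑tet mode. The closest known reaction type is the asymmetric [4+1] annulation of cinchona‑derived ammonium ylides with ortho‑quinone methides generated from 2‑(sulfonylalkyl)phenols. C2'' is controlled by the quinuclidinium group, whose C9 aryl(methoxy)methyl arm shields one face of the planar ylide during the addition, the substitution then inverting that centre stereospecifically to (S). The step needs a single methide and a single closing oxygen, which the substrate secures because only the C3' oxygen is free (no para‑quinone methide through O5', no competing phenoxide), and the excess of salt should trap the unsubstituted methide before it oligomerises. Ring closure should outrun epimerisation of the betaine because the ammonium leaving group sits next to the phenoxide, and the tert‑butyl ester keeps the α‑proton of the product from exchanging under the carbonate.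

Step 14
Reactants: 23 tert‑butyl (2S)‑4‑[7‑geranyl‑6‑(triisopropylsilyloxy)‑1‑benzofuran‑2‑yl]‑6‑(triisopropylsilyloxy)‑2,3‑dihydro‑1‑benzofuran‑2‑carboxylate
Product: 25 2‑[(2S)‑4‑[7‑geranyl‑6‑(triisopropylsilyloxy)‑1‑benzofuran‑2‑yl]‑6‑(triisopropylsilyloxy)‑2,3‑dihydro‑1‑benzofuran‑2‑yl]propan‑2‑ol, via methyl ketone 24 (not isolated)
Conditions: MeMgBr (6 equiv), THF, −20 → 0 °C; aq NH4Cl
Reagents that add atoms: methylmagnesium bromide C[Mg]Br
Why: Double Grignard addition to the ester through the methyl ketone: the stereocentre is α to the carbonyl but addition of the small, weakly basic MeMgBr should be faster than enolisation, so the (S) configuration should be kept.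

Step 15
Reactants: 25 2‑[(2S)‑4‑[7‑geranyl‑6‑(triisopropylsilyloxy)‑1‑benzofuran‑2‑yl]‑6‑(triisopropylsilyloxy)‑2,3‑dihydro‑1‑benzofuran‑2‑yl]propan‑2‑ol
Product: 26 2‑[(2S)‑6‑hydroxy‑2‑(2‑hydroxypropan‑2‑yl)‑2,3‑dihydro‑1‑benzofuran‑4‑yl]‑7‑geranyl‑1‑benzofuran‑6‑ol (CNP0312668.2)
Conditions: Bu4NF (3 equiv), AcOH (3 equiv), THF, 0 °C → rt
Reagents that add atoms: none
Why: Fluoride‑mediated desilylation of both aryl silyl ethers, buffered with acetic acid so that the electron‑rich phenols are not left as phenoxides, with the tertiary alcohol, the stereocentre and the geranyl olefins inert.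

Compound list

1 | 2,4‑dihydroxybenzaldehyde | O=Cc1ccc(O)cc1O | starting material
2 | geranyl bromide | CC(C)=CCC/C(C)=C/CBr | starting material
3 | 3‑geranyl‑2,4‑dihydroxybenzaldehyde | CC(C)=CCC/C(C)=C/Cc1c(O)ccc(C=O)c1O | intermediate
4 | 3‑geranyl‑2‑hydroxy‑4‑(triisopropylsilyloxy)benzaldehyde | CC(C)=CCC/C(C)=C/Cc1c(O[Si](C(C)C)(C(C)C)C(C)C)ccc(C=O)c1O | intermediate
5 | 6‑(2,2‑dibromoethenyl)‑2‑geranyl‑3‑(triisopropylsilyloxy)phenol | CC(C)=CCC/C(C)=C/Cc1c(O[Si](C(C)C)(C(C)C)C(C)C)ccc(C=C(Br)Br)c1O | intermediate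
6 | 2‑bromo‑7‑geranyl‑6‑(triisopropylsilyloxy)‑1‑benzofuran | CC(C)=CCC/C(C)=C/Cc1c(O[Si](C(C)C)(C(C)C)C(C)C)ccc2cc(Br)oc12 | intermediate
7 | 1‑bromo‑3,5‑dimethoxybenzene | COc1cc(Br)cc(OC)c1 | starting material
8 | 2‑bromo‑4,6‑dimethoxybenzaldehyde | COc1cc(Br)c(C=O)c(OC)c1 | intermediate
9 | 2‑bromo‑4,6‑dihydroxybenzaldehyde | O=Cc1c(O)cc(O)cc1Br | intermediate
10 | 2‑bromo‑6‑hydroxy‑4‑(triisopropylsilyloxy)benzaldehyde | O=Cc1c(O)cc(O[Si](C(C)C)(C(C)C)C(C)C)cc1Br | intermediate
11 | [7‑geranyl‑6‑(triisopropylsilyloxy)‑1‑benzofuran‑2‑yl]lithium | CC(C)=CCC/C(C)=C/Cc1c(O[Si](C(C)C)(C(C)C)C(C)C)ccc2cc([Li])oc12 | intermediate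
12 | lithium [7‑geranyl‑6‑(triisopropylsilyloxy)‑1‑benzofuran‑2‑yl]tri(propan‑2‑yloxy)borate | CC(C)=CCC/C(C)=C/Cc1c(O[Si](C(C)C)(C(C)C)C(C)C)ccc2cc([B-](OC(C)C)(OC(C)C)OC(C)C)oc12.[Li+] | intermediate
13 | 2‑[7‑geranyl‑6‑(triisopropylsilyloxy)‑1‑benzofuran‑2‑yl]‑6‑hydroxy‑4‑(triisopropylsilyloxy)benzaldehyde | CC(C)=CCC/C(C)=C/Cc1c(O[Si](C(C)C)(C(C)C)C(C)C)ccc2cc(-c3cc(O[Si](C(C)C)(C(C)C)C(C)C)cc(O)c3C=O)oc12 | intermediate
14 | 3‑[7‑geranyl‑6‑(triisopropylsilyloxy)‑1‑benzofuran‑2‑yl]‑2‑(hydroxymethyl)‑5‑(triisopropylsilyloxy)phenol | CC(C)=CCC/C(C)=C/Cc1c(O[Si](C(C)C)(C(C)C)C(C)C)ccc2cc(-c3cc(O[Si](C(C)C)(C(C)C)C(C)C)cc(O)c3CO)oc12 | intermediate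
15 | 3‑[7‑geranyl‑6‑(triisopropylsilyloxy)‑1‑benzofuran‑2‑yl]‑2‑[(4‑methylphenyl)sulfonylmethyl]‑5‑(triisopropylsilyloxy)phenol | CC(C)=CCC/C(C)=C/Cc1c(O[Si](C(C)C)(C(C)C)C(C)C)ccc2cc(-c3cc(O[Si](C(C)C)(C(C)C)C(C)C)cc(O)c3CS(=O)(=O)c3ccc(C)cc3)oc12 | intermediate
16 | quinidine or quinine (alkaloid stereochemistry not shown here or in 17, 19, 21 and 22) | COc1ccc2nccc(c2c1)C(C1CC2CCN1CC2C=C)O | starting material
17 | O‑methylquinidine or O‑methylquinine | COc1ccc2nccc(c2c1)C(C1CC2CCN1CC2C=C)OC | intermediate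
18 | tert‑butyl bromoacetate | CC(C)(C)OC(=O)CBr | starting material
19 | 1‑(2‑tert‑butoxy‑2‑oxoethyl)‑O‑methylquinidinium or ‑quininium bromide | COc1ccc2nccc(c2c1)C(C1CC2CC[N+]1(CC(=O)OC(C)(C)C)CC2C=C)OC.[Br-] | intermediate
20 | 5‑[7‑geranyl‑6‑(triisopropylsilyloxy)‑1‑benzofuran‑2‑yl]‑6‑methylidene‑3‑(triisopropylsilyloxy)cyclohexa‑2,4‑dien‑1‑one (ring C ortho‑quinone methide) | CC(C)=CCC/C(C)=C/Cc1c(O[Si](C(C)C)(C(C)C)C(C)C)ccc2cc(C3=CC(O[Si](C(C)C)(C(C)C)C(C)C)=CC(=O)C3=C)oc12 | intermediate
21 | ammonium ylide of 19 (carbanion between the quinuclidinium nitrogen and the tert‑butyl ester) | COc1ccc2nccc(c2c1)C(C1CC2CC[N+]1([CH-]C(=O)OC(C)(C)C)CC2C=C)OC | intermediate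
22 | betaine: ring C 3'‑phenoxide whose C2' methylene carries the (R)‑configured CH(CO2tBu) bound to the quinuclidinium nitrogen | COc1ccc2nccc(c2c1)C(C1CC2CC[N+]1([C@@H](C(=O)OC(C)(C)C)Cc1c([O-])cc(O[Si](C(C)C)(C(C)C)C(C)C)cc1-c1cc3ccc(O[Si](C(C)C)(C(C)C)C(C)C)c(C/C=C(\C)CCC=C(C)C)c3o1)CC2C=C)OC | intermediate
23 | tert‑butyl (2S)‑4‑[7‑geranyl‑6‑(triisopropylsilyloxy)‑1‑benzofuran‑2‑yl]‑6‑(triisopropylsilyloxy)‑2,3‑dihydro‑1‑benzofuran‑2‑carboxylate | CC(C)=CCC/C(C)=C/Cc1c(O[Si](C(C)C)(C(C)C)C(C)C)ccc2cc(-c3cc(O[Si](C(C)C)(C(C)C)C(C)C)cc4c3C[C@@H](C(=O)OC(C)(C)C)O4)oc12 | intermediate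
24 | 1‑[(2S)‑4‑[7‑geranyl‑6‑(triisopropylsilyloxy)‑1‑benzofuran‑2‑yl]‑6‑(triisopropylsilyloxy)‑2,3‑dihydro‑1‑benzofuran‑2‑yl]ethan‑1‑one | CC(C)=CCC/C(C)=C/Cc1c(O[Si](C(C)C)(C(C)C)C(C)C)ccc2cc(-c3cc(O[Si](C(C)C)(C(C)C)C(C)C)cc4c3C[C@@H](C(C)=O)O4)oc12 | intermediate
25 | 2‑[(2S)‑4‑[7‑geranyl‑6‑(triisopropylsilyloxy)‑1‑benzofuran‑2‑yl]‑6‑(triisopropylsilyloxy)‑2,3‑dihydro‑1‑benzofuran‑2‑yl]propan‑2‑ol | CC(C)=CCC/C(C)=C/Cc1c(O[Si](C(C)C)(C(C)C)C(C)C)ccc2cc(-c3cc(O[Si](C(C)C)(C(C)C)C(C)C)cc4c3C[C@@H](C(C)(C)O)O4)oc12 | intermediate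
26 | 2‑[(2S)‑6‑hydroxy‑2‑(2‑hydroxypropan‑2‑yl)‑2,3‑dihydro‑1‑benzofuran‑4‑yl]‑7‑geranyl‑1‑benzofuran‑6‑ol | CC(C)=CCC/C(C)=C/Cc1c(O)ccc2cc(-c3cc(O)cc4c3C[C@@H](C(C)(C)O)O4)oc12 | target

Total step count: 15. Longest linear sequence: 10 steps (steps 1, 2, 3, 4, 8, 9, 10, 13, 14, 15).

Steps most likely to fail

Step 13. The alkaloid leaving group may discriminate the two faces of the ylide poorly when the methide carbon carries no substituent, or the betaine may epimerise before ring closure, so the ester would form with low enantiomeric purity. The fallback replaces reagent control by a covalent auxiliary with separation of diastereomers, using the known annulation of an achiral ammonium ylide. It sets out from sulfone 15. (−)‑Menthol is acylated with bromoacetyl bromide (pyridine, CH2Cl2) to (1R,2S,5R)‑menthyl bromoacetate F1, which is quaternised with DABCO to the ammonium bromide F2. F2 is combined with 15 and Cs2CO3 in CH2Cl2 as in step 13, and the two C2'' epimeric menthyl esters are separated by chromatography or crystallisation. The (2S) epimer, menthyl ester F3, is treated with excess MeMgBr as in step 14, which returns to the route at carbinol 25.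

Step 10. The benzylic cation, or the methide formed from it, may be captured by the electron‑rich ring C of a second molecule faster than by sulfinate, giving oligomers, or the acid may start to cyclise the geranyl chain. The fallback is acid‑free and runs through a phenolic Mannich base. It sets out from aldehyde 13. Reductive amination with dimethylamine and NaBH(OAc)3 gives the 2‑(dimethylaminomethyl)phenol F4, and MeI converts it into the trimethylammonium iodide F5. Warming F5 with sodium p‑toluenesulfinate in aqueous MeCN expels trimethylamine and takes up sulfinate at the benzylic carbon, returning to the route at sulfone 15.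

Step 8. Protodeboronation of the furan‑2‑yl borate may outpace transmetalation, or the aqueous base may strip the silyl ether para to the formyl group. The fallback is a base‑free Stille coupling. It sets out from bromide 6. Bromine–lithium exchange (n‑BuLi, THF, −78 °C) and quenching with Bu3SnCl give the isolable tributylstannane F6, which is coupled with bromide 10 using Pd(PPh3)4 and CuI in DMF, returning to the route at aldehyde 13.

Further compounds

F1 | step 13 | (1R,2S,5R)‑menthyl bromoacetate | CC(C)[C@@H]1CC[C@@H](C)C[C@H]1OC(=O)CBr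
F2 | step 13 | 1‑{2‑[(1R,2S,5R)‑menthyloxy]‑2‑oxoethyl}‑4‑aza‑1‑azoniabicyclo[2.2.2]octane bromide | CC(C)[C@@H]1CC[C@@H](C)C[C@H]1OC(=O)C[N+]12CCN(CC1)CC2.[Br-]
F3 | step 13 | (1R,2S,5R)‑menthyl (2S)‑4‑[7‑geranyl‑6‑(triisopropylsilyloxy)‑1‑benzofuran‑2‑yl]‑6‑(triisopropylsilyloxy)‑2,3‑dihydro‑1‑benzofuran‑2‑carboxylate | CC(C)=CCC/C(C)=C/Cc1c(O[Si](C(C)C)(C(C)C)C(C)C)ccc2cc(-c3cc(O[Si](C(C)C)(C(C)C)C(C)C)cc4c3C[C@@H](C(=O)O[C@@H]5C[C@H](C)CC[C@H]5C(C)C)O4)oc12
F4 | step 10 | 2‑[(dimethylamino)methyl]‑3‑[7‑geranyl‑6‑(triisopropylsilyloxy)‑1‑benzofuran‑2‑yl]‑5‑(triisopropylsilyloxy)phenol | CC(C)=CCC/C(C)=C/Cc1c(O[Si](C(C)C)(C(C)C)C(C)C)ccc2cc(-c3cc(O[Si](C(C)C)(C(C)C)C(C)C)cc(O)c3CN(C)C)oc12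
F5 | step 10 | {2‑[7‑geranyl‑6‑(triisopropylsilyloxy)‑1‑benzofuran‑2‑yl]‑6‑hydroxy‑4‑(triisopropylsilyloxy)phenyl}methyl‑trimethylammonium iodide | CC(C)=CCC/C(C)=C/Cc1c(O[Si](C(C)C)(C(C)C)C(C)C)ccc2cc(-c3cc(O[Si](C(C)C)(C(C)C)C(C)C)cc(O)c3C[N+](C)(C)C)oc12.[I-]
F6 | step 8 | tributyl[7‑geranyl‑6‑(triisopropylsilyloxy)‑1‑benzofuran‑2‑yl]stannane | CC(C)=CCC/C(C)=C/Cc1c(O[Si](C(C)C)(C(C)C)C(C)C)ccc2cc([Sn](CCCC)(CCCC)CCCC)oc12
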